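## Retrosynthetic overview

- The target is two trans-fused oxepane–cyclohexane (perhydro-1-benzoxepine) bicycles joined by a CH2CH2 bridge; the exocyclic methylene comes last, from the left-hand cyclohexanone.
- Each bicycle is disconnected to an acyclic all-(R) diepoxide carrying an enol (boron or silicon) nucleophile: an epoxonium ring expansion (six-membered bicyclic oxonium → oxepane) that closes the cyclohexanone in the same event.
- Right-hand oxepane and cyclohexane are formed first, in one step (conjugate vinylation of a diepoxy vinyl ketone, then cascade); MeLi/Ac2O then sets the tertiary acetate and acetylates the secondary alcohol.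
- Left-hand oxepane and cyclohexane are formed second, in one step: cross-metathesis of the allyl group with the same diepoxy vinyl ketone, 1,4-hydrosilylation, second cascade, which leaves the left 3-OH free.
- The diepoxy vinyl ketone comes from Shi epoxidation of a dienyl Weinreb amide, and that from dihydropyran and homoprenyl iodide by nickel-catalysed ring-opening methylation, which fixes the (E)-alkene.

Assumption: 5-iodo-2-methylpent-2-ene is bought as a catalogue compound (the corresponding bromide is sold as well).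
Convention: numbered in-flask intermediates are the species present between two reagent additions; species that live only inside one reagent system (the aldehyde on the way to the acid, mono-epoxides, oxonium ions) are described in words.
Locants of the bicycles follow 1-benzoxepine numbering (O1, C2–C5, C5a, C6–C9, C9a).

## Route

Step 1
Reactants: 1 3,4-dihydro-2H-pyran; 2 5-iodo-2-methylpent-2-ene
Product: 4 6-(4-methylpent-3-en-1-yl)-3,4-dihydro-2H-pyran, via lithiated dihydropyran 3 (not isolated)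
Conditions: t-BuLi, THF/pentane, −78 → 0 °C; then 2, −78 → 23 °C
Reagents that add atoms: tert-butyllithium ([Li]C(C)(C)C)
Why: Deprotonation of the vinylic C–H next to oxygen gives the 2-lithio enol ether 3 (the lithium is carried by 3 only), which is alkylated by the primary iodide in an SN2 reaction (alkylation of an α-lithiated enol ether); no stereocenter is formed.

Step 2
Reactants: 4 6-(4-methylpent-3-en-1-yl)-3,4-dihydro-2H-pyran
Product: 5 (4E)-5,9-dimethyldeca-4,8-dien-1-ol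
Conditions: MeMgBr (3 equiv), NiCl2(PPh3)2 (5 mol%), toluene, 80 °C; aq NH4Cl
Reagents that add atoms: methylmagnesium bromide (C[Mg]Br)
Why: Wenkert–Kocienski nickel-catalysed coupling, in which zerovalent nickel inserts into the vinylic C–O bond and methyl replaces oxygen with retention, so the ring geometry becomes the (E)-trisubstituted alkene that later dictates the trans ring fusion.

Step 3
Reactants: 5 (4E)-5,9-dimethyldeca-4,8-dien-1-ol
Product: 6 (4E)-5,9-dimethyldeca-4,8-dienoic acid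
Conditions: TEMPO (0.2 equiv), PhI(OAc)2 (2.2 equiv), MeCN/H2O 1:1, 23 °C
Reagents that add atoms: water (O)
Why: Oxoammonium (TEMPO) oxidation of the primary alcohol through the aldehyde hydrate to the acid, which leaves the trisubstituted alkenes untouched.

Step 4
Reactants: 6 (4E)-5,9-dimethyldeca-4,8-dienoic acid
Product: 8 (4E)-N-methoxy-N,5,9-trimethyldeca-4,8-dienamide, via acyl imidazole 7 (not isolated)
Conditions: 1,1'-carbonyldiimidazole (1.2 equiv), CH2Cl2, 23 °C; then MeNH(OMe)·HCl (1.5 equiv)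
Reagents that add atoms: N,O-dimethylhydroxylamine hydrochloride (CNOC.Cl); 1,1'-carbonyldiimidazole (O=C(n1ccnc1)n1ccnc1)
Why: Acyl-imidazole activation followed by amidation (Weinreb amide formation); the imidazolyl group from the coupling agent is carried by 7 only and leaves as imidazole, and no stereocenter is involved.

Step 5
Reactants: 8 (4E)-N-methoxy-N,5,9-trimethyldeca-4,8-dienamide
Product: 9 3-[(2R,3R)-3-{2-[(2R)-3,3-dimethyloxiran-2-yl]ethyl}-3-methyloxiran-2-yl]-N-methoxy-N-methylpropanamide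
Conditions: D-fructose-derived Shi ketone (0.6 equiv), KHSO5 (as 2KHSO5·KHSO4·K2SO4), K2CO3, Bu4NHSO4, MeCN/CH2(OMe)2/aq Na2B4O7 (pH 10.5), 0 °C
Reagents that add atoms: potassium peroxymonosulfate ([K+].[O-]S(=O)(=O)OO)
Why: Shi asymmetric epoxidation, in which the chiral dioxirane attacks both trisubstituted alkenes through the spiro transition state from the same face and so gives the (R,R) internal and (R) terminal epoxides (about 10:1 per alkene), the amide being inert.

Step 6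
Reactants: 9 3-[(2R,3R)-3-{2-[(2R)-3,3-dimethyloxiran-2-yl]ethyl}-3-methyloxiran-2-yl]-N-methoxy-N-methylpropanamide
Product: 10 5-[(2R,3R)-3-{2-[(2R)-3,3-dimethyloxiran-2-yl]ethyl}-3-methyloxiran-2-yl]pent-1-en-3-one
Conditions: CH2=CHMgBr (1.5 equiv), THF, −78 → 0 °C; inverse quench into cold aq NH4Cl
Reagents that add atoms: vinylmagnesium bromide (C=C[Mg]Br)
Why: Weinreb ketone synthesis, in which the chelated tetrahedral magnesium intermediate stops at the ketone stage and the trisubstituted epoxides do not react with the Grignard reagent below 0 °C.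

Step 7
Reactants: 10 5-[(2R,3R)-3-{2-[(2R)-3,3-dimethyloxiran-2-yl]ethyl}-3-methyloxiran-2-yl]pent-1-en-3-one
Product: 13 (3R,5aR,6R,9aR)-3-hydroxy-2,2,5a-trimethyl-6-(prop-2-en-1-yl)octahydro-1-benzoxepin-7(2H)-one, via enol borinate 11 (not isolated), via borinate ester 12 (not isolated)
Conditions: 9-vinyl-9-BBN (1.2 equiv), CH2Cl2, 23 °C; then 9-BBN-OTf (15 mol%), 2,6-di-tert-butyl-4-methylpyridine (DTBMP, 0.5 equiv), −78 °C; pH 7 buffer/MeOH
Reagents that add atoms: 9-vinyl-9-borabicyclo[3.3.1]nonane (C=CB1C2CCCC1CCC2)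
Why: Proposed new method: a borinyl-relay epoxonium ring expansion terminated by a boron enolate; the vinylborane adds 1,4 to the s-cis vinyl ketone through a six-membered boron-to-oxygen-bound transition state and gives the regiodefined (Z)-enol borinate 11, catalytic 9-BBN-OTf then borylates the terminal epoxide oxygen, the neighbouring epoxide oxygen opens it at the tertiary carbon to a bicyclic epoxonium ion (a six-membered cyclic oxonium fused to the oxirane), and anti attack of the enolate carbon on the tertiary oxonium carbon through a chair cleaves that C–O bond, which enlarges the oxonium ring to the oxepane and closes the cyclohexanone (inversion at C5a gives the trans fusion, the (Z)-enolate puts the allyl group equatorial at C6, C3 and C9a are carried over from the epoxides), after which the O-borylated oxocarbenium passes its borinyl cation to the next epoxide so that the chain runs on catalytic initiator; the closest known reaction types are the conjugate addition of B-alkenyl-9-BBN reagents to methyl vinyl ketone and the silyl-triflate-promoted oxa-/carbacyclisation of diepoxy silyl enol ethers, and new are the boron enolate as terminating nucleophile and the boron relay.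

Step 8
Reactants: 13 (3R,5aR,6R,9aR)-3-hydroxy-2,2,5a-trimethyl-6-(prop-2-en-1-yl)octahydro-1-benzoxepin-7(2H)-one
Product: 15 (3R,5aR,6R,7S,9aR)-2,2,5a,7-tetramethyl-6-(prop-2-en-1-yl)decahydro-1-benzoxepine-3,7-diyl diacetate, via dilithium dialkoxide 14 (not isolated)
Conditions: MeLi (3.5 equiv), Et2O, −78 → 0 °C; then Ac2O (8 equiv), DMAP, 0 → 23 °C
Reagents that add atoms: methyllithium (C[Li]); acetic anhydride (CC(=O)OC(C)=O)
Why: 1,2-Addition of methyllithium from the equatorial direction, because the axial trajectory is blocked by the syn-axial 5a-methyl group, gives the axial tertiary alkoxide (7S), and both lithium alkoxides of 14 are then O-acetylated in the flask (alkoxide acylation).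

Step 9
Reactants: 15 (3R,5aR,6R,7S,9aR)-2,2,5a,7-tetramethyl-6-(prop-2-en-1-yl)decahydro-1-benzoxepine-3,7-diyl diacetate; 10 5-[(2R,3R)-3-{2-[(2R)-3,3-dimethyloxiran-2-yl]ethyl}-3-methyloxiran-2-yl]pent-1-en-3-one
Product: 16 (3R,5aR,6R,7S,9aR)-6-{(2E)-6-[(2R,3R)-3-{2-[(2R)-3,3-dimethyloxiran-2-yl]ethyl}-3-methyloxiran-2-yl]-4-oxohex-2-en-1-yl}-2,2,5a,7-tetramethyldecahydro-1-benzoxepine-3,7-diyl diacetate
Conditions: 10 (2 equiv), second-generation Hoveyda–Grubbs catalyst RuCl2(H2IMes)(=CH-C6H4-2-O-i-Pr) (5 mol%), CH2Cl2, 40 °C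
Reagents that add atoms: none
Why: Olefin cross-metathesis between the terminal allyl group and the electron-poor vinyl ketone, which homodimerises only slowly, gives the (E)-enone selectively, while epoxides and acetates are inert to the ruthenium carbene.

Step 10
Reactants: 16 (3R,5aR,6R,7S,9aR)-6-{(2E)-6-[(2R,3R)-3-{2-[(2R)-3,3-dimethyloxiran-2-yl]ethyl}-3-methyloxiran-2-yl]-4-oxohex-2-en-1-yl}-2,2,5a,7-tetramethyldecahydro-1-benzoxepine-3,7-diyl diacetate
Product: 19 (3R,5aR,6R,7S,9aR)-6-{2-[(3R,5aR,6R,9aR)-3-hydroxy-2,2,5a-trimethyl-7-oxodecahydro-1-benzoxepin-6-yl]ethyl}-2,2,5a,7-tetramethyldecahydro-1-benzoxepine-3,7-diyl diacetate, via triethylsilyl enol ether 17 (not isolated), via triethylsilyl ether 18 (not isolated)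
Conditions: Et3SiH (1.5 equiv), RhCl(PPh3)3 (2 mol%), toluene, 50 °C; evaporate; Et3SiOTf (0.3 equiv), DTBMP, CH2Cl2, −78 °C; then HF·pyridine, THF, 0 °C
Reagents that add atoms: triethylsilane (CC[SiH](CC)CC)
Why: Rhodium-catalysed 1,4-hydrosilylation gives the regiodefined (Z)-silyl enol ether 17, and the known silyl-triflate-promoted epoxonium ring expansion with enol silane termination (oxa-/carbacyclisation of diepoxy enol silanes) then builds the second oxepane and cyclohexanone with C3 and C9a of the new bicycle retained from the epoxides, C5a inverted (trans fusion) and the C6 side chain equatorial (it is α to the ketone, so also thermodynamically secured); the triethylsilyl group is relayed from the enol ether of 17 to the 3-oxygen of 18, and fluoride then cleaves that silyl ether.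

Step 11
Reactants: 19 (3R,5aR,6R,7S,9aR)-6-{2-[(3R,5aR,6R,9aR)-3-hydroxy-2,2,5a-trimethyl-7-oxodecahydro-1-benzoxepin-6-yl]ethyl}-2,2,5a,7-tetramethyldecahydro-1-benzoxepine-3,7-diyl diacetate
Product: 20 (3R,5aR,6R,7S,9aR)-6-{2-[(3R,5aR,6S,9aR)-3-hydroxy-2,2,5a-trimethyl-7-methylidenedecahydro-1-benzoxepin-6-yl]ethyl}-2,2,5a,7-tetramethyldecahydro-1-benzoxepine-3,7-diyl diacetate
Conditions: Zn, CH2Br2, TiCl4 (reagent pre-formed in THF, −40 → 5 °C), CH2Cl2, 0 → 23 °C
Reagents that add atoms: dibromomethane (BrCBr)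
Why: Takai–Lombardo methylenation with the gem-dimetallic zinc/titanium reagent is non-basic and selective for the ketone over the acetates, so the α-stereocenter and both esters are kept.

## Compound list

1 | 3,4-dihydro-2H-pyran | C1=COCCC1 | starting material
2 | 5-iodo-2-methylpent-2-ene | CC(C)=CCCI | starting material
3 | 6-lithio-3,4-dihydro-2H-pyran | [Li]C1=CCCCO1 | intermediate (not isolated)
4 | 6-(4-methylpent-3-en-1-yl)-3,4-dihydro-2H-pyran | CC(C)=CCCC1=CCCCO1 | intermediate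
5 | (4E)-5,9-dimethyldeca-4,8-dien-1-ol | OCCC/C=C(\C)CCC=C(C)C | intermediate
6 | (4E)-5,9-dimethyldeca-4,8-dienoic acid | OC(=O)CC/C=C(\C)CCC=C(C)C | intermediate
7 | 1-[(4E)-5,9-dimethyldeca-4,8-dienoyl]-1H-imidazole | O=C(CC/C=C(\C)CCC=C(C)C)n1ccnc1 | intermediate (not isolated)
8 | (4E)-N-methoxy-N,5,9-trimethyldeca-4,8-dienamide | CON(C)C(=O)CC/C=C(\C)CCC=C(C)C | intermediate
9 | 3-[(2R,3R)-3-{2-[(2R)-3,3-dimethyloxiran-2-yl]ethyl}-3-methyloxiran-2-yl]-N-methoxy-N-methylpropanamide | CON(C)C(=O)CC[C@H]1O[C@]1(C)CC[C@H]1OC1(C)C | intermediate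
10 | 5-[(2R,3R)-3-{2-[(2R)-3,3-dimethyloxiran-2-yl]ethyl}-3-methyloxiran-2-yl]pent-1-en-3-one | C=CC(=O)CC[C@H]1O[C@]1(C)CC[C@H]1OC1(C)C | intermediate
11 | 9-{[(4Z)-7-[(2R,3R)-3-{2-[(2R)-3,3-dimethyloxiran-2-yl]ethyl}-3-methyloxiran-2-yl]hepta-1,4-dien-5-yl]oxy}-9-borabicyclo[3.3.1]nonane | C=CC/C=C(\OB1C2CCCC1CCC2)CC[C@H]1O[C@]1(C)CC[C@H]1OC1(C)C | intermediate (not isolated)
12 | (3R,5aR,6R,9aR)-3-[(9-borabicyclo[3.3.1]nonan-9-yl)oxy]-2,2,5a-trimethyl-6-(prop-2-en-1-yl)octahydro-1-benzoxepin-7(2H)-one | C=CC[C@@H]1[C@@]2(C)CC[C@@H](OB3C4CCCC3CCC4)C(C)(C)O[C@@H]2CCC1=O | intermediate (not isolated)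
13 | (3R,5aR,6R,9aR)-3-hydroxy-2,2,5a-trimethyl-6-(prop-2-en-1-yl)octahydro-1-benzoxepin-7(2H)-one | C=CC[C@@H]1[C@@]2(C)CC[C@@H](O)C(C)(C)O[C@@H]2CCC1=O | intermediate
14 | dilithium (3R,5aR,6R,7S,9aR)-2,2,5a,7-tetramethyl-6-(prop-2-en-1-yl)decahydro-1-benzoxepine-3,7-bis(olate) | C=CC[C@@H]1[C@@]2(C)CC[C@@H]([O-])C(C)(C)O[C@@H]2CC[C@]1(C)[O-].[Li+].[Li+] | intermediate (not isolated)
15 | (3R,5aR,6R,7S,9aR)-2,2,5a,7-tetramethyl-6-(prop-2-en-1-yl)decahydro-1-benzoxepine-3,7-diyl diacetate | C=CC[C@@H]1[C@@]2(C)CC[C@@H](OC(C)=O)C(C)(C)O[C@@H]2CC[C@]1(C)OC(C)=O | intermediate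
16 | (3R,5aR,6R,7S,9aR)-6-{(2E)-6-[(2R,3R)-3-{2-[(2R)-3,3-dimethyloxiran-2-yl]ethyl}-3-methyloxiran-2-yl]-4-oxohex-2-en-1-yl}-2,2,5a,7-tetramethyldecahydro-1-benzoxepine-3,7-diyl diacetate | O=C(/C=C/C[C@@H]1[C@@]2(C)CC[C@@H](OC(C)=O)C(C)(C)O[C@@H]2CC[C@]1(C)OC(C)=O)CC[C@H]1O[C@]1(C)CC[C@H]1OC1(C)C | intermediate
17 | (3R,5aR,6R,7S,9aR)-6-{(3Z)-6-[(2R,3R)-3-{2-[(2R)-3,3-dimethyloxiran-2-yl]ethyl}-3-methyloxiran-2-yl]-4-[(triethylsilyl)oxy]hex-3-en-1-yl}-2,2,5a,7-tetramethyldecahydro-1-benzoxepine-3,7-diyl diacetate | CC[Si](CC)(CC)O/C(CC[C@H]1O[C@]1(C)CC[C@H]1OC1(C)C)=C\CC[C@@H]1[C@@]2(C)CC[C@@H](OC(C)=O)C(C)(C)O[C@@H]2CC[C@]1(C)OC(C)=O | intermediate (not isolated)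
18 | (3R,5aR,6R,7S,9aR)-2,2,5a,7-tetramethyl-6-{2-[(3R,5aR,6R,9aR)-2,2,5a-trimethyl-7-oxo-3-[(triethylsilyl)oxy]decahydro-1-benzoxepin-6-yl]ethyl}decahydro-1-benzoxepine-3,7-diyl diacetate | O=C1CC[C@H]2OC(C)(C)[C@H](O[Si](CC)(CC)CC)CC[C@]2(C)[C@H]1CC[C@@H]1[C@@]2(C)CC[C@@H](OC(C)=O)C(C)(C)O[C@@H]2CC[C@]1(C)OC(C)=O | intermediate (not isolated)
19 | (3R,5aR,6R,7S,9aR)-6-{2-[(3R,5aR,6R,9aR)-3-hydroxy-2,2,5a-trimethyl-7-oxodecahydro-1-benzoxepin-6-yl]ethyl}-2,2,5a,7-tetramethyldecahydro-1-benzoxepine-3,7-diyl diacetate | O=C1CC[C@H]2OC(C)(C)[C@H](O)CC[C@]2(C)[C@H]1CC[C@@H]1[C@@]2(C)CC[C@@H](OC(C)=O)C(C)(C)O[C@@H]2CC[C@]1(C)OC(C)=O | intermediate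
20 | (3R,5aR,6R,7S,9aR)-6-{2-[(3R,5aR,6S,9aR)-3-hydroxy-2,2,5a-trimethyl-7-methylidenedecahydro-1-benzoxepin-6-yl]ethyl}-2,2,5a,7-tetramethyldecahydro-1-benzoxepine-3,7-diyl diacetate (CNP0412606.2) | C=C1CC[C@H]2OC(C)(C)[C@H](O)CC[C@]2(C)[C@H]1CC[C@@H]1[C@@]2(C)CC[C@@H](OC(C)=O)C(C)(C)O[C@@H]2CC[C@]1(C)OC(C)=O | target

## Step count and risks

Total step count: 11. Longest linear sequence: 11 steps (1 and 2 to 20; enone 10 is used twice, in steps 7 and 9).

Steps most likely to fail: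

Step 7 (the proposed new method). The enol borinate may be too weak a carbon nucleophile for the epoxonium ion, or its own boron may start the cascade unselectively at 23 °C. The fallback uses known chemistry, sets out from 10 and comes back at 13. CuBr·SMe2-catalysed conjugate addition of CH2=CHMgBr to 10 with Me3SiCl in THF at −78 °C gives the (Z)-silyl enol ether trimethyl{[(4Z)-7-(diepoxyalkyl)hepta-1,4-dien-5-yl]oxy}silane F1. The established cascade (Me3SiOTf, DTBMP, CH2Cl2, −78 °C) converts it into the bicyclic ketone trimethylsilyl ether F2, and dilute HCl in THF removes the silyl group to give 13.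

Step 8. Methyllithium may enolise the hindered ketone, or the 1,3-diaxially crowded tertiary alkoxide may acetylate incompletely. The fallback sets out from 13 and comes back at 14 (and so 15). Dimethylsulfoxonium methylide (Me3S(O)I, NaH, DMSO) adds reversibly and delivers CH2 equatorially, giving the spiro-epoxide with axial oxygen, (3R,5aR,6R,7S,9aR)-2,2,5a-trimethyl-6-(prop-2-en-1-yl)octahydro-2H-spiro[1-benzoxepine-7,2'-oxiran]-3-ol F3. LiBHEt3 opens it at the CH2 carbon to the diol (3R,5aR,6R,7S,9aR)-2,2,5a,7-tetramethyl-6-(prop-2-en-1-yl)decahydro-1-benzoxepine-3,7-diol F4. n-BuLi (2 equiv) turns F4 into 14, and Ac2O then gives 15.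

Step 10. The tertiary acetate of 17 may ionise under the silyl triflate, and the telescoped hydrosilylation/cascade may be inefficient on this large substrate. The fallback reverses the order of the two halves so that both acetates are introduced after the last Lewis-acid step; it sets out from 13 (which has the configuration of the left-hand bicycle as well) and comes back at 20. t-BuMe2SiOTf/2,6-lutidine gives the silyl ether (3R,5aR,6R,9aR)-3-{[tert-butyl(dimethyl)silyl]oxy}-2,2,5a-trimethyl-6-(prop-2-en-1-yl)octahydro-1-benzoxepin-7(2H)-one F5. Zn/CH2Br2/TiCl4 then gives the methylidene compound tert-butyl(dimethyl){[(3R,5aR,6S,9aR)-2,2,5a-trimethyl-7-methylidene-6-(prop-2-en-1-yl)decahydro-1-benzoxepin-3-yl]oxy}silane F6. Cross-metathesis with 10 (same catalyst as step 9) gives the (E)-enone F7, and Et3SiH/RhCl(PPh3)3 converts it into the (Z)-triethylsilyl enol ether F8. Et3SiOTf/DTBMP at −78 °C gives the bis-silyl ether ketone F9, and pyridinium p-toluenesulfonate in MeOH removes only the triethylsilyl group to give the hydroxy ketone F10. MeLi gives the dilithium dialkoxide F11, Ac2O the diacetate silyl ether F12, and HF·pyridine then gives 20.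

## Further compounds

F1 | step 7 | trimethyl{[(4Z)-7-[(2R,3R)-3-{2-[(2R)-3,3-dimethyloxiran-2-yl]ethyl}-3-methyloxiran-2-yl]hepta-1,4-dien-5-yl]oxy}silane | C=CC/C=C(\O[Si](C)(C)C)CC[C@H]1O[C@]1(C)CC[C@H]1OC1(C)C
F2 | step 7 | (3R,5aR,6R,9aR)-2,2,5a-trimethyl-6-(prop-2-en-1-yl)-3-[(trimethylsilyl)oxy]octahydro-1-benzoxepin-7(2H)-one | C=CC[C@@H]1[C@@]2(C)CC[C@@H](O[Si](C)(C)C)C(C)(C)O[C@@H]2CCC1=O
F3 | step 8 | (3R,5aR,6R,7S,9aR)-2,2,5a-trimethyl-6-(prop-2-en-1-yl)octahydro-2H-spiro[1-benzoxepine-7,2'-oxiran]-3-ol (oxirane oxygen axial, cis to the 5a-methyl) | C=CC[C@@H]1[C@@]2(C)CC[C@@H](O)C(C)(C)O[C@@H]2CC[C@]13OC3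
F4 | step 8 | (3R,5aR,6R,7S,9aR)-2,2,5a,7-tetramethyl-6-(prop-2-en-1-yl)decahydro-1-benzoxepine-3,7-diol | C=CC[C@@H]1[C@@]2(C)CC[C@@H](O)C(C)(C)O[C@@H]2CC[C@]1(C)O
F5 | step 10 | (3R,5aR,6R,9aR)-3-{[tert-butyl(dimethyl)silyl]oxy}-2,2,5a-trimethyl-6-(prop-2-en-1-yl)octahydro-1-benzoxepin-7(2H)-one | C=CC[C@@H]1[C@@]2(C)CC[C@@H](O[Si](C)(C)C(C)(C)C)C(C)(C)O[C@@H]2CCC1=O
F6 | step 10 | tert-butyl(dimethyl){[(3R,5aR,6S,9aR)-2,2,5a-trimethyl-7-methylidene-6-(prop-2-en-1-yl)decahydro-1-benzoxepin-3-yl]oxy}silane | C=CC[C@@H]1[C@@]2(C)CC[C@@H](O[Si](C)(C)C(C)(C)C)C(C)(C)O[C@@H]2CCC1=C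
F7 | step 10 | (4E)-6-[(3R,5aR,6S,9aR)-3-{[tert-butyl(dimethyl)silyl]oxy}-2,2,5a-trimethyl-7-methylidenedecahydro-1-benzoxepin-6-yl]-1-[(2R,3R)-3-{2-[(2R)-3,3-dimethyloxiran-2-yl]ethyl}-3-methyloxiran-2-yl]hex-4-en-3-one | O=C(/C=C/C[C@@H]1[C@@]2(C)CC[C@@H](O[Si](C)(C)C(C)(C)C)C(C)(C)O[C@@H]2CCC1=C)CC[C@H]1O[C@]1(C)CC[C@H]1OC1(C)C
F8 | step 10 | (Z)-triethylsilyl enol ether of F7 (3-[(triethylsilyl)oxy]hex-3-ene, silyloxy group cis to the chain leading to the bicycle) | CC[Si](CC)(CC)O/C(CC[C@H]1O[C@]1(C)CC[C@H]1OC1(C)C)=C\CC[C@@H]1[C@@]2(C)CC[C@@H](O[Si](C)(C)C(C)(C)C)C(C)(C)O[C@@H]2CCC1=C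
F9 | step 10 | (3R,5aR,6R,9aR)-6-{2-[(3R,5aR,6S,9aR)-3-{[tert-butyl(dimethyl)silyl]oxy}-2,2,5a-trimethyl-7-methylidenedecahydro-1-benzoxepin-6-yl]ethyl}-2,2,5a-trimethyl-3-[(triethylsilyl)oxy]octahydro-1-benzoxepin-7(2H)-one | C=C1CC[C@H]2OC(C)(C)[C@H](O[Si](C)(C)C(C)(C)C)CC[C@]2(C)[C@H]1CC[C@@H]1[C@@]2(C)CC[C@@H](O[Si](CC)(CC)CC)C(C)(C)O[C@@H]2CCC1=O
F10 | step 10 | (3R,5aR,6R,9aR)-6-{2-[(3R,5aR,6S,9aR)-3-{[tert-butyl(dimethyl)silyl]oxy}-2,2,5a-trimethyl-7-methylidenedecahydro-1-benzoxepin-6-yl]ethyl}-3-hydroxy-2,2,5a-trimethyloctahydro-1-benzoxepin-7(2H)-one | C=C1CC[C@H]2OC(C)(C)[C@H](O[Si](C)(C)C(C)(C)C)CC[C@]2(C)[C@H]1CC[C@@H]1[C@@]2(C)CC[C@@H](O)C(C)(C)O[C@@H]2CCC1=O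
F11 | step 10 | dilithium 3,7-bis(olate) formed from F10 and methyllithium (7S, axial oxygen) | C=C1CC[C@H]2OC(C)(C)[C@H](O[Si](C)(C)C(C)(C)C)CC[C@]2(C)[C@H]1CC[C@@H]1[C@@]2(C)CC[C@@H]([O-])C(C)(C)O[C@@H]2CC[C@]1(C)[O-].[Li+].[Li+]
F12 | step 10 | tert-butyldimethylsilyl ether of 20 at the left-hand 3-hydroxyl | C=C1CC[C@H]2OC(C)(C)[C@H](O[Si](C)(C)C(C)(C)C)CC[C@]2(C)[C@H]1CC[C@@H]1[C@@]2(C)CC[C@@H](OC(C)=O)C(C)(C)O[C@@H]2CC[C@]1(C)OC(C)=O
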